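The quinone ring A (C1, C2, C3, C4, C4a, C8a in naphthoquinone numbering, C2 bearing the side chain) is cut into three pieces. C1 comes from carbon monoxide, C2–C3 from a terminal alkyne that already carries the complete (S)-configured side chain, and C4 from a carbene carbon attached to the hydroquinone ring B. A Dötz benzannulation of pentacarbonyl[(2,5-dimethoxyphenyl)(methoxy)methylidene]chromium with silyl-protected (S)-6-methylhept-5-en-1-yn-3-ol joins them in one operation: C3–C4 by alkyne insertion, C1–C2 by CO insertion, C1–C8a by electrocyclic closure onto the free ortho carbon. (NH4)2Ce(NO3)6 work-up gives the quinone. The step exploits the para-dioxygenated ring A with unsubstituted C3. Esterification and oxidative demethylation of ring B finish the route.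

Key step: step 5

Assumption: naphthazarins (5,8-dihydroxy-1,4-naphthoquinones) equilibrate rapidly between the tautomer with the side chain on the quinone ring and the one with it on the dihydroxybenzene ring, so both drawings denote the target. The stereocenter is (S), the alkannin series.

Step 1
Reactants: 1 methyl (2S)-oxirane-2-carboxylate (methyl (S)-glycidate); 2 (2-methylprop-1-en-1-yl)magnesium bromide
Product: 3 methyl (2S)-2-hydroxy-5-methylhex-4-enoate
Conditions: CuBr·SMe2 (cat.), THF, −40 to −20 °C; aq NH4Cl
Reagents that add atoms: none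
Why: Copper-catalysed epoxide opening by the vinyl Grignard reagent (organocuprate SN2 at the unsubstituted epoxide carbon) should outrun ester attack at low temperature and leaves C2 untouched, so the (S) configuration of the glycidate becomes the carbinol configuration of the side chain.

Step 2
Reactants: 3 methyl (2S)-2-hydroxy-5-methylhex-4-enoate
Product: 4 methyl (2S)-2-[(tert-butyldimethylsilyl)oxy]-5-methylhex-4-enoate
Conditions: TBSCl, imidazole, DMF, 0 °C to rt
Reagents that add atoms: tert-butyldimethylsilyl chloride, CC(C)(C)[Si](C)(C)Cl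
Why: Standard silylation of a secondary alcohol at oxygen, which does not touch the stereocenter.

Step 3
Reactants: 4 methyl (2S)-2-[(tert-butyldimethylsilyl)oxy]-5-methylhex-4-enoate
Product: 6 tert-butyldimethyl{[(3S)-6-methylhept-5-en-1-yn-3-yl]oxy}silane, via silyloxy aldehyde 5 (not isolated)
Conditions: DIBAL-H, CH2Cl2, −78 °C; then MeOH, dimethyl (1-diazo-2-oxopropyl)phosphonate, K2CO3, −78 °C to rt; aq potassium sodium tartrate
Reagents that add atoms: dimethyl (1-diazo-2-oxopropyl)phosphonate, CC(=O)C(=[N+]=[N-])P(=O)(OC)OC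
Why: DIBAL-H at −78 °C stops at the aluminium hemiacetal, and the aldehyde released by methanol is converted in the same flask into the terminal alkyne by the Ohira–Bestmann variant of the Seyferth–Gilbert homologation, conditions under which an α-silyloxy stereocenter should keep its configuration.

Step 4
Reactants: 7 2-bromo-1,4-dimethoxybenzene; 8 chromium hexacarbonyl Cr(CO)6
Product: 11 pentacarbonyl[(2,5-dimethoxyphenyl)(methoxy)methylidene]chromium, via (2,5-dimethoxyphenyl)lithium 9 (not isolated), via lithium acylchromate 10 (not isolated)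
Conditions: n-BuLi, THF, −78 °C; Cr(CO)6, −78 °C to rt; solvent exchange, Me3OBF4, CH2Cl2, 0 °C to rt
Reagents that add atoms: trimethyloxonium tetrafluoroborate, C[O+](C)C.F[B-](F)(F)F
Why: Fischer carbene synthesis by bromine–lithium exchange, addition of the aryllithium to a CO ligand of Cr(CO)6 and O-methylation of the resulting acylchromate with the oxonium salt.

Step 5
Reactants: 11 pentacarbonyl[(2,5-dimethoxyphenyl)(methoxy)methylidene]chromium; 6 tert-butyldimethyl{[(3S)-6-methylhept-5-en-1-yn-3-yl]oxy}silane
Product: 13 2-[(1S)-1-[(tert-butyldimethylsilyl)oxy]-4-methylpent-3-en-1-yl]-5,8-dimethoxynaphthalene-1,4-dione, via tricarbonylchromium naphthol complex 12 (not isolated)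
Conditions: THF, 50 °C, argon; then (NH4)2Ce(NO3)6, MeCN/H2O, 0 °C
Reagents that add atoms: water, O
Why: Loss of one CO from 11 lets the alkyne insert into the Cr=C bond (C3–C4, vinylcarbene), CO insertion gives a chromium-bound vinylketene (C1–C2), and 6π-electrocyclisation onto the only unsubstituted ortho carbon of the aryl group (C1–C8a) followed by tautomerisation gives the naphthol complex 12; (NH4)2Ce(NO3)6 (tetravalent cerium) then removes the metal and oxidises the 4-methoxy-1-naphthol ring to the quinone, water supplying the C4 oxygen. The closest known reaction type is the Dötz benzannulation of aryl(alkoxy)carbene chromium complexes with terminal alkynes followed by oxidative work-up. Ring A is closed by a disrotatory 6π-electrocyclic closure of the dienylketene, a formal [3+2+1] assembly of three atoms of the carbene complex, two alkyne carbons and one CO. No stereocenter is created in the product: the propargylic (S) center is a spectator that should keep its configuration, and the planar chirality of 12 disappears on demetallation. The step needs regioselectivity, secured by the terminal alkyne, whose substituted carbon ends up next to the CO-derived C1 for steric reasons, and chemoselectivity in the oxidation, secured by the free naphthol ring being far more electron-rich than the dimethoxy ring B and the isolated trisubstituted alkene.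

Step 6
Reactants: 13 2-[(1S)-1-[(tert-butyldimethylsilyl)oxy]-4-methylpent-3-en-1-yl]-5,8-dimethoxynaphthalene-1,4-dione
Product: 14 2-[(1S)-1-hydroxy-4-methylpent-3-en-1-yl]-5,8-dimethoxynaphthalene-1,4-dione
Conditions: HF·pyridine, pyridine, THF, 0 °C to rt
Reagents that add atoms: none
Why: Fluoride-mediated cleavage of the silyl ether under buffered, non-basic conditions that a quinone tolerates, without breaking the C–O bond at the stereocenter.

Step 7
Reactants: 14 2-[(1S)-1-hydroxy-4-methylpent-3-en-1-yl]-5,8-dimethoxynaphthalene-1,4-dione; 15 tiglic acid ((2E)-2-methylbut-2-enoic acid)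
Product: 16 (1S)-1-(5,8-dimethoxy-1,4-dioxo-1,4-dihydronaphthalen-2-yl)-4-methylpent-3-en-1-yl (2E)-2-methylbut-2-enoate
Conditions: DCC, DMAP (cat.), CH2Cl2, 0 °C to rt
Reagents that add atoms: none
Why: Steglich esterification acylates the only hydroxyl group at oxygen, so the (S) center and the (E) geometry of the tiglate are retained.

Step 8
Reactants: 16 (1S)-1-(5,8-dimethoxy-1,4-dioxo-1,4-dihydronaphthalen-2-yl)-4-methylpent-3-en-1-yl (2E)-2-methylbut-2-enoate
Product: 18 (1S)-1-(5,8-dihydroxy-1,4-dioxo-1,4-dihydronaphthalen-2-yl)-4-methylpent-3-en-1-yl (2E)-2-methylbut-2-enoate (target), via naphthalene-1,4,5,8-tetrone 17 (not isolated)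
Conditions: AgO, 6 M HNO3, 1,4-dioxane, rt, short contact; then aq Na2S2O4 (1 equiv), 0 °C
Reagents that add atoms: water, O
Why: Oxidative demethylation of the p-dimethoxybenzene ring by AgO (divalent silver) in nitric acid should give the bis-quinone, with water supplying the new oxygens, and one equivalent of dithionite reduces it to the naphthazarin, whose tautomer with the side chain on the quinone ring is the target as drawn.

Compound list
1 | methyl (2S)-oxirane-2-carboxylate | COC(=O)[C@@H]1CO1 | starting material
2 | (2-methylprop-1-en-1-yl)magnesium bromide | CC(C)=C[Mg]Br | starting material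
3 | methyl (2S)-2-hydroxy-5-methylhex-4-enoate | COC(=O)[C@@H](O)CC=C(C)C | intermediate
4 | methyl (2S)-2-[(tert-butyldimethylsilyl)oxy]-5-methylhex-4-enoate | COC(=O)[C@@H](O[Si](C)(C)C(C)(C)C)CC=C(C)C | intermediate
5 | (2S)-2-[(tert-butyldimethylsilyl)oxy]-5-methylhex-4-enal | O=C[C@@H](O[Si](C)(C)C(C)(C)C)CC=C(C)C | intermediate
6 | tert-butyldimethyl{[(3S)-6-methylhept-5-en-1-yn-3-yl]oxy}silane | C#C[C@@H](O[Si](C)(C)C(C)(C)C)CC=C(C)C | intermediate
7 | 2-bromo-1,4-dimethoxybenzene | COc1ccc(OC)c(Br)c1 | starting material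
8 | chromium hexacarbonyl | O=C=[Cr](=C=O)(=C=O)(=C=O)(=C=O)=C=O | starting material
9 | (2,5-dimethoxyphenyl)lithium | [Li]c1cc(OC)ccc1OC | intermediate
10 | lithium pentacarbonyl[(2,5-dimethoxyphenyl)(oxido)methylidene]chromate | [Li+].[O-]C(c1cc(OC)ccc1OC)=[Cr](=C=O)(=C=O)(=C=O)(=C=O)=C=O | intermediate
11 | pentacarbonyl[(2,5-dimethoxyphenyl)(methoxy)methylidene]chromium | COC(c1cc(OC)ccc1OC)=[Cr](=C=O)(=C=O)(=C=O)(=C=O)=C=O | intermediate
12 | tricarbonyl{η6-2-[(1S)-1-[(tert-butyldimethylsilyl)oxy]-4-methylpent-3-en-1-yl]-4,5,8-trimethoxynaphthalen-1-ol}chromium (metal fragment drawn unbonded, coordinated to the new ring) | CC(C)(C)[Si](C)(C)O[C@@H](CC=C(C)C)c1cc(OC)c2c(OC)ccc(OC)c2c1O.O=C=[Cr](=C=O)=C=O | intermediate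
13 | 2-[(1S)-1-[(tert-butyldimethylsilyl)oxy]-4-methylpent-3-en-1-yl]-5,8-dimethoxynaphthalene-1,4-dione | CC(C)(C)[Si](C)(C)O[C@@H](CC=C(C)C)C1=CC(=O)c2c(OC)ccc(OC)c2C1=O | intermediate
14 | 2-[(1S)-1-hydroxy-4-methylpent-3-en-1-yl]-5,8-dimethoxynaphthalene-1,4-dione | O[C@@H](CC=C(C)C)C1=CC(=O)c2c(OC)ccc(OC)c2C1=O | intermediate
15 | tiglic acid, (2E)-2-methylbut-2-enoic acid | C/C=C(\C)C(=O)O | starting material
16 | (1S)-1-(5,8-dimethoxy-1,4-dioxo-1,4-dihydronaphthalen-2-yl)-4-methylpent-3-en-1-yl (2E)-2-methylbut-2-enoate | C/C=C(\C)C(=O)O[C@@H](CC=C(C)C)C1=CC(=O)c2c(OC)ccc(OC)c2C1=O | intermediate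
17 | (1S)-4-methyl-1-(1,4,5,8-tetraoxo-1,4,5,8-tetrahydronaphthalen-2-yl)pent-3-en-1-yl (2E)-2-methylbut-2-enoate | C/C=C(\C)C(=O)O[C@@H](CC=C(C)C)C1=CC(=O)C2=C(C1=O)C(=O)C=CC2=O | intermediate
18 | (1S)-1-(5,8-dihydroxy-1,4-dioxo-1,4-dihydronaphthalen-2-yl)-4-methylpent-3-en-1-yl (2E)-2-methylbut-2-enoate | C/C=C(\C)C(=O)O[C@@H](CC=C(C)C)C1=CC(=O)c2c(O)ccc(O)c2C1=O | target

Total step count: 8. Longest linear sequence: 7 steps (steps 1, 2, 3, 5, 6, 7, 8); the carbene branch (step 4) joins at step 5.

Steps most likely to fail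

Step 8. The strongly acidic oxidising medium may hydrate or cyclise the prenyl alkene or ionise the allylic ester, and over-reduction in the work-up may expel the tiglate. The fallback sets out from 16 and shifts the oxidation level between the rings, so that neither AgO nor a bis-quinone is needed. Reductive acetylation (Zn dust, Ac2O, NaOAc, rt) should give (1S)-1-(1,4-diacetoxy-5,8-dimethoxynaphthalen-2-yl)-4-methylpent-3-en-1-yl tiglate F1. In F1 the dimethoxy ring is now the electron-rich one, and (NH4)2Ce(NO3)6 in MeCN/H2O at 0 °C should oxidise it to the 5,8-diacetoxy-1,4-naphthoquinone F2, with the side chain on the acetoxylated ring. Mild methanolysis of the two aryl acetates (K2CO3 cat., MeOH, 0 °C), which should leave the hindered conjugated alkyl ester alone, gives the naphthazarin and so returns to the route at 18.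

Step 5. Alkyne uptake may stall through chelation of the ortho-methoxy group to chromium, or the vinylcarbene intermediate may collapse to indene, furan or cyclobutenone products instead of inserting CO. The fallback sets out from 7 and 6, builds the same ring by a Moore cyclisation and returns at 13.
- Elimination–[2+2] cycloaddition of 7 with 1,1-dimethoxyethene (NaNH2, THF) should give 2,5,7,7-tetramethoxybicyclo[4.2.0]octa-1,3,5-triene F3.
- Aqueous HCl hydrolyses it to 3,6-dimethoxybenzocyclobutenone F4.
- Geminal bromination (NBS, radical initiation) gives the 8,8-dibromo ketone F5, and hydrolysis (AgO2CCF3, aq MeCN) gives 3,6-dimethoxybenzocyclobutenedione F6.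
- Alkyne 6 is deprotonated (n-BuLi, THF, −78 °C) to the lithium acetylide F7, which adds to one carbonyl of the symmetric dione to give the alkynyl carbinol F8.
- Heating F8 in toluene or xylene should open the four-membered ring to a ketene, close it onto the alkyne and transfer hydrogen, giving 13 directly. Because the dione is symmetric, no regiochemical issue arises.

Step 3. Over-reduction of the ester and base-induced epimerisation of the α-silyloxy aldehyde during the one-pot homologation may erode yield and enantiopurity. The fallback sets out from 4 and returns at 6. DIBAL-H reduction at −78 °C with isolation of aldehyde 5 is followed by a Corey–Fuchs sequence under aprotic conditions. CBr4, PPh3 and Et3N in CH2Cl2 at 0 °C give tert-butyl{[(3S)-1,1-dibromo-6-methylhepta-1,5-dien-3-yl]oxy}dimethylsilane F9. Two equivalents of n-BuLi in THF at −78 °C convert F9 into the lithium acetylide F7 (the same species as in the fallback for step 5), and an aqueous quench gives 6.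

Further compounds
F1 | step 8 | (1S)-1-(1,4-diacetoxy-5,8-dimethoxynaphthalen-2-yl)-4-methylpent-3-en-1-yl (2E)-2-methylbut-2-enoate | C/C=C(\C)C(=O)O[C@@H](CC=C(C)C)c1cc(OC(C)=O)c2c(OC)ccc(OC)c2c1OC(C)=O
F2 | step 8 | (1S)-1-(1,4-diacetoxy-5,8-dioxo-5,8-dihydronaphthalen-2-yl)-4-methylpent-3-en-1-yl (2E)-2-methylbut-2-enoate | C/C=C(\C)C(=O)O[C@@H](CC=C(C)C)c1cc(OC(C)=O)c2C(=O)C=CC(=O)c2c1OC(C)=O
F3 | step 5 | 2,5,7,7-tetramethoxybicyclo[4.2.0]octa-1,3,5-triene | COc1ccc(OC)c2c1CC2(OC)OC
F4 | step 5 | 2,5-dimethoxybicyclo[4.2.0]octa-1,3,5-trien-7-one | COc1ccc(OC)c2c1CC2=O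
F5 | step 5 | 8,8-dibromo-2,5-dimethoxybicyclo[4.2.0]octa-1,3,5-trien-7-one | COc1ccc(OC)c2c1C(Br)(Br)C2=O
F6 | step 5 | 2,5-dimethoxybicyclo[4.2.0]octa-1,3,5-triene-7,8-dione | COc1ccc(OC)c2c1C(=O)C2=O
F7 | step 5 | {(3S)-3-[(tert-butyldimethylsilyl)oxy]-6-methylhept-5-en-1-yn-1-yl}lithium | [Li]C#C[C@@H](O[Si](C)(C)C(C)(C)C)CC=C(C)C
F8 | step 5 | 8-{(3S)-3-[(tert-butyldimethylsilyl)oxy]-6-methylhept-5-en-1-yn-1-yl}-8-hydroxy-2,5-dimethoxybicyclo[4.2.0]octa-1,3,5-trien-7-one | COc1ccc(OC)c2c1C(=O)C2(O)C#C[C@@H](O[Si](C)(C)C(C)(C)C)CC=C(C)C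
F9 | step 3 | tert-butyl{[(3S)-1,1-dibromo-6-methylhepta-1,5-dien-3-yl]oxy}dimethylsilane | BrC(Br)=C[C@@H](O[Si](C)(C)C(C)(C)C)CC=C(C)C
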